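**1.** You asked for a quick number, so I began from the slowness of Thursday's run. Its target stood at 1.3% of the charge at 20.0 min, lower than Wednesday's 7.3%, with a scatter of 0.5 percentage points.

| setting | Wednesday's | Thursday's | south-west | south | north-west |
|---|---|---|---|---|---|
| starting material | 0.024 M | 0.28 M | 0.020 M | 0.060 M | 0.20 M |
| partner | 0.12 M | 0.12 M | 0.120 M | 0.120 M | 0.120 M |
| remark | run made earlier | run made earlier |  |  |  |
| time |  |  | 30 min | 30 min | 30 min |

| run | time / min | target / % |
|---|---|---|
| Wednesday's | 1.50 | 0.8 |
| Wednesday's | 3.00 | 1.9 |
| Wednesday's | 5.00 | 3.1 |
| Wednesday's | 8.00 | 4.8 |
| Wednesday's | 12.0 | 5.3 |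
| Wednesday's | 20.0 | 7.3 |
| Thursday's | 1.50 | 0 |
| Thursday's | 3.00 | 0 |
| Thursday's | 5.00 | 0 |
| Thursday's | 8.00 | 0.6 |
| Thursday's | 12.0 | 0.3 |
| Thursday's | 20.0 | 1.3 |

(each reading ± 0.5 percentage points)

- [target] at the end for south-west, south, north-west, in this order
- how that number moves from the first to the last of them (falls all the way / rises all the way / rises, then falls / falls, then rises / hardly changes)

**2.** Wednesday's starting material was 0.200 of the partner charge and Thursday's was 2.33, so Thursday's flask held more starting material than partner.

**3.** Your forecast gave 0.0021 M, 0.0028 M and 0.004 M, a row that rises all the way: “I therefore expect a modest rise with concentration”.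

**4.** My reckoning differed, and it rested on a guess. I followed one molecule of starting material and supposed that it first takes up a partner, then needs a second one. For south I got 0.500 as the free share, the fraction of the partner charge unbound once each molecule of starting material has taken one partner. For south-west it was 0.833.

**5.** I scored each flask as bound share times free share, both as fractions of the partner charge: 0.160 for Wednesday's run, 0.139 for south-west and 0.250 for south. This score peaks at 0.0600 M, half the partner charge. Scaling Wednesday's last reading in proportion to time and score gave 0.00228 M for south-west and 0.00411 M for south.

**6.** In north-west, partner is the limiting reagent, so the free share is zero, as in Thursday's run. Thursday's reading shows that zero is too strong, so I gave no number, but I placed north-west below south. We parted on the shape: I expected a rise, then a fall.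

**7.** The flasks gave 0.00196 M, 0.00380 M and 0.00196 M: the row rises, then falls, turning at 0.072 M.

    starting material + partner ⇌ intermediate (K = 88.0 M⁻¹, k = 19.0 M⁻¹ min⁻¹)
    partner + intermediate → target (k = 0.100 M⁻¹ min⁻¹)
    partner + intermediate → side product (k = 0.220 M⁻¹ min⁻¹)
    target ⇌ isomer of the product (K = 0.910, k = 0.120 min⁻¹)

In south-west, with the other concentrations as charged, the forward binding step alone gave starting material a half-life of 0.30 min, far shorter than the 26 min of intermediate passing into side product by that step alone, and at 30.0 min intermediate stood at 39.7% of the starting material charged against 9.80% for target. At 15.0 min, south-west's free share, reckoned from the charges as 83.3%, stood against 78.9% of the partner charge left, south's 50.0% against 45.9%, and north-west, charged with more starting material than partner, had 9.26% of its partner charge left.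

(The runs were generated by integration on assumed constants, and the scatter is random.)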